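**Assumption:** The target SMILES has no axis descriptor. I take it to be the single 2,2'-binaphthyl-1,1'-diol atropisomer (aR). The only stereogenic element is the hindered biaryl axis, which has four ortho substituents (OH, Me, OH, Me) and is configurationally stable. If the product proves to be the other atropisomer, the enantiomeric catalyst is used.

## Retrosynthetic overview
1. Disconnect the C2–C2' biaryl bond. This leaves two copies of 5-isopropyl-3,8-dimethylnaphthalen-1-ol (8-hydroxycadalene). The axis is set in the last step by a catalytic, enantioselective oxidative phenol homo-coupling.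
2. Ring B of the naphthol is closed by an intramolecular Friedel–Crafts acylation of a 4-aryl-3-methylbut-3-enoic acid. The resulting keto-enol tautomerizes to the naphthol.
3. The aryl–alkenyl acid comes from a Heck reaction of thymyl triflate with 3-methylbut-3-enoic acid.
4. Thymol already carries the para iPr/Me pattern of ring A, and its OH carbon becomes the ring-fusion carbon C4a.

## Route

**Step 1**
Reactants: 1 (thymol, 2-isopropyl-5-methylphenol); 2 (triflic anhydride)
Product: 3 (thymyl triflate, 2-isopropyl-5-methylphenyl trifluoromethanesulfonate)
Conditions: Tf2O (1.2 equiv), pyridine, CH2Cl2, 0 °C → rt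
Reagents that add atoms: Tf2O, O=S(=O)(OS(=O)(=O)C(F)(F)F)C(F)(F)F (adds the SO2CF3 group)
Why: O-Sulfonylation of the phenol turns the unreactive C–O bond into a pseudohalide for Pd chemistry; no stereocenter is involved.

**Step 2**
Reactants: 3 (thymyl triflate); 4 (3-methylbut-3-enoic acid)
Product: 5 (4-(2-isopropyl-5-methylphenyl)-3-methylbut-3-enoic acid; the alkene geometry and double-bond position isomers all converge in Step 3)
Conditions: Pd(OAc)2 (5 mol %), dppp (10 mol %), i-Pr2NEt (3 equiv), DMF, 100 °C
Reagents that add atoms: none beyond reactant 4
Why: A cationic-pathway Mizoroki–Heck reaction puts the aryl group on the terminal CH2 of the 1,1-disubstituted alkene. The carboxylate survives as its ammonium salt, and no stereocenter is created.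

**Step 3**
Reactants: 5
Product: 6 (5-isopropyl-3,8-dimethylnaphthalen-1-ol)
Conditions: Eaton's reagent (7.7 wt % P2O5 in MsOH), 50 °C, 2 h
Reagents that add atoms: none (dehydrating acid; only H2O is lost)
Why: Intramolecular Friedel–Crafts acylation closes the ring at the only free ortho carbon. Strong acid equilibrates the alkene isomers through the tertiary cation, so the cis (Z) acyl/aryl geometry needed for ring closure is accessible. The resulting 3-methylnaphthalen-1(2H)-one tautomerizes to the aromatic naphthol; there is no stereocenter.

**Step 4**
Reactants: 6 (two equivalents)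
Product: 7 (Parviflorene H, (aR)-5,5'-diisopropyl-3,3',8,8'-tetramethyl-[2,2'-binaphthalene]-1,1'-diol)
Conditions: chiral oxovanadium(IV) Schiff-base catalyst (Sasai-type, 10 mol %), O2 (1 atm), CH2Cl2 or toluene, rt, 2–3 d
Reagents that add atoms: none (O2 is the terminal oxidant and leaves as H2O)
Why: Vanadium-catalyzed asymmetric oxidative phenol coupling joins two bound naphthol radicals at C2, ortho to OH. The chiral ligand sphere sets the biaryl axis during C–C bond formation, and the hindered axis cannot racemize afterwards.

## Compound list
1 | thymol | Cc1ccc(C(C)C)c(O)c1 | starting material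
2 | triflic anhydride | O=S(=O)(OS(=O)(=O)C(F)(F)F)C(F)(F)F | starting material
3 | 2-isopropyl-5-methylphenyl triflate | Cc1ccc(C(C)C)c(OS(=O)(=O)C(F)(F)F)c1 | intermediate
4 | 3-methylbut-3-enoic acid | CC(=C)CC(=O)O | starting material
5 | 4-(2-isopropyl-5-methylphenyl)-3-methylbut-3-enoic acid (alkene isomer mixture) | Cc1ccc(C(C)C)c(C=C(C)CC(=O)O)c1 | intermediate
6 | 5-isopropyl-3,8-dimethylnaphthalen-1-ol (achiral) | Cc1cc2c(C(C)C)ccc(C)c2c(O)c1 | intermediate
7 | Parviflorene H, (aR) axis (SMILES as given; it cannot encode the axis) | Cc1cc2c(C(C)C)ccc(C)c2c(O)c1-c1c(C)cc2c(C(C)C)ccc(C)c2c1O | target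

**Total steps:** 4. **Longest linear sequence:** 4 (1 → 3 → 5 → 6 → 7).

## Three steps most likely to fail
1. **Step 4 (regio- and enantioselective coupling).** The competing coupling modes are 4,4' and 2,4' (C4 is free, though hindered by the peri iPr), and ee may be modest.
   Fallback: block C4 of 6 with Br (NBS), then couple, then remove the Br by hydrogenolysis. Alternatively, couple racemically with FeCl3 and resolve through the bis-camphanate diastereomers.
2. **Step 2 (Heck on a hindered ortho-iPr triflate with a β,γ-unsaturated acid).** Yield and alkene isomer ratios are uncertain.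
   Fallback: convert 3 to the aryl pinacolboronate (Miyaura borylation), then Suzuki-couple it with ethyl 4-bromo-3-methylbut-2-enoate. Saponify to give the 3-methyl-but-2-enoic acid analogue of 5, which cyclizes in Step 3.
3. **Step 3 (Friedel–Crafts closure ortho to the peri methyl).** Risks are iPr loss or migration in the superacid and a hindered cyclization site.
   Fallback: hydrogenate the alkene of 5, cyclize the saturated acid chloride with SnCl4 to the 3-methyl-1-tetralone, then aromatize with DDQ or Pd/C.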